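**Plan**

1. The target is (−)-epicatechin-(4β→8)-(2R,3R)-taxifolin. The retrosynthesis cuts, in this order: the nine O-benzyl groups; the lower C3–OH (back to a C3=C4 enol silane); the lower C4–C4a bond (ring F opens to a siloxyalkyne hanging from O1); the lower O1–C2 bond; and the interflavan bond C4 (ring C)–C8 (ring D).
2. Forward: rings A, C and B are bought as (−)-epicatechin, and ring D is joined to C4 of ring C as 3,5-bis(benzyloxy)phenol. Its free OH (the future O1) is etherified with a ring E propargylic carbinol and the alkyne is oxidised to a siloxyalkyne. Ring F is then closed and hydroxylated at C3, and all benzyl groups are removed.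
3. Enabling feature: ring D carbon C4a lies between O1 and O5 and para to O7 (phloroglucinol pattern). Once C8 bears the flavanyl group, C4a is the only free carbon ortho to O1, so an acylium equivalent at C4, held three atoms from O1, can close ring F only there.
4. The C4 carbonyl arrives after the interflavan bond and in masked form. Ring D therefore stays electron-rich for the coupling, the 4→8 connectivity follows from the construction, and the enol silane formed is the handle for the C3 hydroxyl.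
5. Stereochemistry: upper C2 and C3 are bought. Upper C4 is relayed from C3 (trans attack). Lower C2 comes from one lipase-resolved carbinol with Mitsunobu inversion. Lower C3 is relayed from C2 (attack anti to ring E).

Key step: step 9

Remark: flavonoid numbering is used. Rings A, C, B belong to the upper unit and rings D (phloroglucinol), F (pyranone), E (catechol) to the lower unit. Compounds 1, 5 and 7 are assumed to be commercial.

**Step 1**
Reactants: 1 (−)-epicatechin
Product: 2 5,7,3',4'-tetra-O-benzyl-(−)-epicatechin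
Conditions: BnBr (4.2 equiv), K2CO3, DMF, 0 °C to rt, N2
Reagents that add atoms: benzyl bromide, BrCc1ccccc1
Why: Williamson ether synthesis in which K2CO3 deprotonates only the four phenols, so the secondary 3-OH stays free and C2 and C3 are untouched.

**Step 2**
Reactants: 2 5,7,3',4'-tetra-O-benzyl-(−)-epicatechin
Product: 3 4β-(2-ethoxyethoxy)-5,7,3',4'-tetra-O-benzyl-(−)-epicatechin (2,3-cis, 3,4-trans)
Conditions: DDQ (2 equiv), 2-ethoxyethanol (excess), CH2Cl2, rt
Reagents that add atoms: 2-ethoxyethanol, CCOCCO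
Why: DDQ benzylic oxidation, in which hydride abstraction from C4 gives a cation stabilised by the dialkoxy ring A and the alcohol should add on the β face, trans to the axial 3-OH.

**Step 3**
Reactants: 3 4β-(2-ethoxyethoxy)-5,7,3',4'-tetra-O-benzyl-(−)-epicatechin
Product: 4 4β-(2-ethoxyethoxy)-3,5,7,3',4'-penta-O-benzyl-(−)-epicatechin
Conditions: NaH, BnBr, DMF, 0 °C to rt
Reagents that add atoms: benzyl bromide, BrCc1ccccc1
Why: Williamson ether synthesis on the 3-alkoxide, which masks the only aliphatic OH for steps 7 and 8 with a group that leaves together with all the others in step 11.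

**Step 4**
Reactants: 4 4β-(2-ethoxyethoxy)-3,5,7,3',4'-penta-O-benzyl-(−)-epicatechin; 5 3,5-bis(benzyloxy)phenol (3 equiv)
Product: 6 2-[3,5,7,3',4'-penta-O-benzyl-(−)-epicatechin-4β-yl]-3,5-bis(benzyloxy)phenol
Conditions: Me3SiOSO2CF3 (cat.), CH2Cl2, −78 °C; Et3N quench
Reagents that add atoms: none
Why: Friedel–Crafts alkylation by the flavan C4 cation (the standard interflavan bond formation), in which the arene should enter on the β face trans to the axial 3-OBn group and at a carbon ortho to the free OH, because these two equivalent sites are flanked by the small OH while the third lies between two OBn groups, in parallel with the C8 over C6 preference of benzylated flavan-3-ols.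

**Step 5**
Reactants: 7 3,4-bis(benzyloxy)benzaldehyde
Product: 9 racemic 1-[3,4-bis(benzyloxy)phenyl]prop-2-yn-1-yl acetate, via bromomagnesium alkoxide 8 (not isolated)
Conditions: HC≡CMgBr, THF, 0 °C; then Ac2O, 0 °C to rt
Reagents that add atoms: ethynylmagnesium bromide, C#C[Mg]Br; acetic anhydride, CC(=O)OC(C)=O
Why: Grignard addition to the aldehyde followed by acylation of the alkoxide in the same flask, racemic by design.

**Step 6**
Reactants: 9 racemic 1-[3,4-bis(benzyloxy)phenyl]prop-2-yn-1-yl acetate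
Product: 10 (R)-1-[3,4-bis(benzyloxy)phenyl]prop-2-yn-1-ol
Conditions: immobilised Candida antarctica lipase B, n-BuOH (3 equiv), MTBE, 35 °C, stopped just under half conversion; chromatography
Reagents that add atoms: none
Why: Lipase-catalysed kinetic resolution by transesterification, in which the ester enantiomer that places the aryl group in the large pocket and the ethynyl group in the medium pocket, here (R), should be deacylated faster, setting the only stereocentre made by catalysis.

**Step 7**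
Reactants: 6 2-[3,5,7,3',4'-penta-O-benzyl-(−)-epicatechin-4β-yl]-3,5-bis(benzyloxy)phenol; 10 (R)-1-[3,4-bis(benzyloxy)phenyl]prop-2-yn-1-ol
Product: 11 (S)-1-[3,4-bis(benzyloxy)phenyl]prop-2-yn-1-yl ether of phenol 6
Conditions: n-Bu3P, N,N,N',N'-tetramethylazodicarboxamide, toluene, 0 °C to rt
Reagents that add atoms: none
Why: Mitsunobu reaction, in which SN2 displacement of the oxyphosphonium ion by the phenoxide inverts the carbinol centre and so installs the spatial arrangement of lower C2, with the non-polar solvent and low temperature disfavouring ionisation.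

**Step 8**
Reactants: 11 (S)-1-[3,4-bis(benzyloxy)phenyl]prop-2-yn-1-yl ether of phenol 6
Product: 14 (R)-1-[3,4-bis(benzyloxy)phenyl]-3-(triisopropylsiloxy)prop-2-yn-1-yl ether of phenol 6 (same spatial arrangement at C2), via lithium acetylide 12 (not isolated), via lithium ynolate 13 (not isolated)
Conditions: n-BuLi (1.05 equiv), THF, −78 °C; t-BuOOLi (from t-BuOOH and LiN(SiMe3)2), −78 to 0 °C; i-Pr3SiOSO2CF3, −78 to 0 °C
Reagents that add atoms: tert-butyl hydroperoxide (used as its lithium salt), CC(C)(C)OO; triisopropylsilyl trifluoromethanesulfonate, CC(C)[Si](C(C)C)(C(C)C)OS(=O)(=O)C(F)(F)F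
Why: Oxidation of a lithium acetylide by lithium tert-butyl peroxide to the ynolate and O-silylation by the bulky silyl triflate, the standard route from terminal alkynes to siloxyalkynes, which raises C4 to the acid oxidation level without touching C2.

**Step 9**
Reactants: 14 (R)-1-[3,4-bis(benzyloxy)phenyl]-3-(triisopropylsiloxy)prop-2-yn-1-yl ether of phenol 6
Product: 16 (2S)-5,7,3',4'-tetra-O-benzyl-4-(triisopropylsiloxy)flav-3-ene bearing the penta-O-benzyl-(−)-epicatechin-4β-yl group at C8, via silyl ketenium ion 15 (not isolated)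
Conditions: (CF3SO2)2NH (10 mol %), 4 Å MS, CH2Cl2, −78 to −20 °C, dark; Et3N quench
Reagents that add atoms: none
Why: (CF3SO2)2NH protonates the electron-rich siloxyalkyne at C3 to give the linear silyl ketenium ion 15, its sp carbon C4 is attacked by ring D carbon C4a, and loss of the ring proton restores aromaticity, returns the acid and leaves C4 as a TIPS enol ether, so the step is a catalytic isomerisation. The closest known reaction type is the Brønsted acid-catalysed carbocyclisation of arene-tethered siloxyalkynes to tetralone enol silanes, a Friedel–Crafts acylation at the enol ether level, here with an oxygen in place of one CH2 of the tether. Ring F closes in the 6-endo-dig mode, both alkyne carbons ending inside the ring. No stereocentre is created: C2 should pass through unchanged because carbon protonation of the ynol ether outruns protonation of the weakly basic aryl ether O1 and the cationic C3=C4=O unit next to C2 then disfavours heterolysis of C2–O1, and the C3=C4 bond made here is what lets C2 control C3 in step 10. Regioselectivity is secured by the substrate, since C8 already bears the flavanyl group and C4a is the only free carbon ortho to O1, which fixes the 4→8 connectivity, and C4a, activated by O1, O5 and O7, should outcompete ring E (5-endo closure, one activating oxygen) and ring A (macrocyclic closure). Survival of the acid-labile interflavan bond rests on catalytic acid at low temperature, conditions no harsher than those of step 4.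

**Step 10**
Reactants: 16 (2S)-5,7,3',4'-tetra-O-benzyl-4-(triisopropylsiloxy)flav-3-ene bearing the penta-O-benzyl-(−)-epicatechin-4β-yl group at C8
Product: 19 3,5,7,3',4'-penta-O-benzyl-(−)-epicatechin-(4β→8)-5,7,3',4'-tetra-O-benzyl-(2R,3R)-taxifolin (lower 3-OH free), via siloxy epoxide 17 (not isolated), via 3-O-TIPS ketone 18 (not isolated)
Conditions: dimethyldioxirane (1.1 equiv), acetone/CH2Cl2, −78 to −20 °C; then HF·pyridine, THF, 0 °C
Reagents that add atoms: dimethyldioxirane, CC1(C)OO1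
Why: Rubottom oxidation, in which the dioxirane should attack the enol silane on the face anti to the C2 aryl group (as known for flavanone enol derivatives), the labile siloxy epoxide opens at C4 with silyl shift while the new C3–O bond stays intact to give the 2,3-trans (3R) ketol, and fluoride removes the silyl group under non-basic conditions.

**Step 11**
Reactants: 19 3,5,7,3',4'-penta-O-benzyl-(−)-epicatechin-(4β→8)-5,7,3',4'-tetra-O-benzyl-(2R,3R)-taxifolin
Product: 20 (−)-epicatechin-(4β→8)-(2R,3R)-taxifolin (target; upper unit 2R,3R,4R, lower unit 2R,3R)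
Conditions: H2 (1 atm), Pd(OH)2/C, THF/MeOH/H2O, rt
Reagents that add atoms: none
Why: Hydrogenolysis of the nine benzyl ethers under neutral conditions, which in the flavonoid series leaves the chelated aryl ketone, the interflavan bond and the ring C2–O1 bonds intact and avoids the acid or base that would epimerise ring F.

**Compound list**

1 | (−)-epicatechin | C1c2c(O)cc(O)cc2O[C@H](c2ccc(O)c(O)c2)[C@@H]1O | starting material
2 | 5,7,3',4'-tetra-O-benzyl-(−)-epicatechin | C1c2c(OCc3ccccc3)cc(OCc3ccccc3)cc2O[C@H](c2ccc(OCc3ccccc3)c(OCc3ccccc3)c2)[C@@H]1O | intermediate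
3 | 4β-(2-ethoxyethoxy)-5,7,3',4'-tetra-O-benzyl-(−)-epicatechin | CCOCCO[C@H]1c2c(OCc3ccccc3)cc(OCc3ccccc3)cc2O[C@H](c2ccc(OCc3ccccc3)c(OCc3ccccc3)c2)[C@@H]1O | intermediate
4 | 4β-(2-ethoxyethoxy)-3,5,7,3',4'-penta-O-benzyl-(−)-epicatechin | CCOCCO[C@H]1c2c(OCc3ccccc3)cc(OCc3ccccc3)cc2O[C@H](c2ccc(OCc3ccccc3)c(OCc3ccccc3)c2)[C@@H]1OCc1ccccc1 | intermediate
5 | 3,5-bis(benzyloxy)phenol | Oc1cc(OCc2ccccc2)cc(OCc2ccccc2)c1 | starting material
6 | 2-[3,5,7,3',4'-penta-O-benzyl-(−)-epicatechin-4β-yl]-3,5-bis(benzyloxy)phenol | Oc1cc(OCc2ccccc2)cc(OCc2ccccc2)c1[C@H]1c2c(OCc3ccccc3)cc(OCc3ccccc3)cc2O[C@H](c2ccc(OCc3ccccc3)c(OCc3ccccc3)c2)[C@@H]1OCc1ccccc1 | intermediate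
7 | 3,4-bis(benzyloxy)benzaldehyde | O=Cc1ccc(OCc2ccccc2)c(OCc2ccccc2)c1 | starting material
8 | racemic bromomagnesium 1-[3,4-bis(benzyloxy)phenyl]prop-2-yn-1-olate | C#CC(O[Mg]Br)c1ccc(OCc2ccccc2)c(OCc2ccccc2)c1 | intermediate
9 | racemic 1-[3,4-bis(benzyloxy)phenyl]prop-2-yn-1-yl acetate | C#CC(OC(C)=O)c1ccc(OCc2ccccc2)c(OCc2ccccc2)c1 | intermediate
10 | (R)-1-[3,4-bis(benzyloxy)phenyl]prop-2-yn-1-ol | O[C@@H](c1ccc(OCc2ccccc2)c(OCc2ccccc2)c1)C#C | intermediate
11 | (S)-1-[3,4-bis(benzyloxy)phenyl]prop-2-yn-1-yl ether of phenol 6 | C#C[C@@H](c1ccc(OCc2ccccc2)c(OCc2ccccc2)c1)Oc1cc(OCc2ccccc2)cc(OCc2ccccc2)c1[C@H]1c2c(OCc3ccccc3)cc(OCc3ccccc3)cc2O[C@H](c2ccc(OCc3ccccc3)c(OCc3ccccc3)c2)[C@@H]1OCc1ccccc1 | intermediate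
12 | lithium acetylide of 11 | [Li]C#C[C@@H](c1ccc(OCc2ccccc2)c(OCc2ccccc2)c1)Oc1cc(OCc2ccccc2)cc(OCc2ccccc2)c1[C@H]1c2c(OCc3ccccc3)cc(OCc3ccccc3)cc2O[C@H](c2ccc(OCc3ccccc3)c(OCc3ccccc3)c2)[C@@H]1OCc1ccccc1 | intermediate
13 | lithium ynolate derived from 12 | [Li]OC#C[C@@H](c1ccc(OCc2ccccc2)c(OCc2ccccc2)c1)Oc1cc(OCc2ccccc2)cc(OCc2ccccc2)c1[C@H]1c2c(OCc3ccccc3)cc(OCc3ccccc3)cc2O[C@H](c2ccc(OCc3ccccc3)c(OCc3ccccc3)c2)[C@@H]1OCc1ccccc1 | intermediate
14 | (R)-1-[3,4-bis(benzyloxy)phenyl]-3-(triisopropylsiloxy)prop-2-yn-1-yl ether of phenol 6 | CC(C)[Si](C(C)C)(C(C)C)OC#C[C@@H](c1ccc(OCc2ccccc2)c(OCc2ccccc2)c1)Oc1cc(OCc2ccccc2)cc(OCc2ccccc2)c1[C@H]1c2c(OCc3ccccc3)cc(OCc3ccccc3)cc2O[C@H](c2ccc(OCc3ccccc3)c(OCc3ccccc3)c2)[C@@H]1OCc1ccccc1 | intermediate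
15 | silyl ketenium bis(trifluoromethanesulfonyl)imide formed by C3 protonation of 14 | CC(C)[Si](C(C)C)(C(C)C)[O+]=C=C[C@@H](c1ccc(OCc2ccccc2)c(OCc2ccccc2)c1)Oc1cc(OCc2ccccc2)cc(OCc2ccccc2)c1[C@H]1c2c(OCc3ccccc3)cc(OCc3ccccc3)cc2O[C@H](c2ccc(OCc3ccccc3)c(OCc3ccccc3)c2)[C@@H]1OCc1ccccc1.[N-](S(=O)(=O)C(F)(F)F)S(=O)(=O)C(F)(F)F | intermediate
16 | (2S)-5,7,3',4'-tetra-O-benzyl-4-(triisopropylsiloxy)-8-[penta-O-benzyl-(−)-epicatechin-4β-yl]flav-3-ene | CC(C)[Si](C(C)C)(C(C)C)OC1=C[C@@H](c4ccc(OCc5ccccc5)c(OCc5ccccc5)c4)Oc2c1c(OCc5ccccc5)cc(OCc5ccccc5)c2[C@H]3c4c(OCc5ccccc5)cc(OCc5ccccc5)cc4O[C@H](c4ccc(OCc5ccccc5)c(OCc5ccccc5)c4)[C@@H]3OCc5ccccc5 | intermediate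
17 | 3,4-epoxide of 16, oxygen on the face anti to the C2 aryl group | CC(C)[Si](C(C)C)(C(C)C)O[C@@]12O[C@@H]1[C@@H](c4ccc(OCc5ccccc5)c(OCc5ccccc5)c4)Oc3c2c(OCc5ccccc5)cc(OCc5ccccc5)c3[C@H]6c4c(OCc5ccccc5)cc(OCc5ccccc5)cc4O[C@H](c4ccc(OCc5ccccc5)c(OCc5ccccc5)c4)[C@@H]6OCc5ccccc5 | intermediate
18 | 3-O-triisopropylsilyl ether of 19 | O=C1c2c(OCc5ccccc5)cc(OCc5ccccc5)c([C@H]3c4c(OCc5ccccc5)cc(OCc5ccccc5)cc4O[C@H](c4ccc(OCc5ccccc5)c(OCc5ccccc5)c4)[C@@H]3OCc5ccccc5)c2O[C@H](c2ccc(OCc5ccccc5)c(OCc5ccccc5)c2)[C@H]1O[Si](C(C)C)(C(C)C)C(C)C | intermediate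
19 | 3,5,7,3',4'-penta-O-benzyl-(−)-epicatechin-(4β→8)-5,7,3',4'-tetra-O-benzyl-(2R,3R)-taxifolin | O=C1c2c(OCc5ccccc5)cc(OCc5ccccc5)c([C@H]3c4c(OCc5ccccc5)cc(OCc5ccccc5)cc4O[C@H](c4ccc(OCc5ccccc5)c(OCc5ccccc5)c4)[C@@H]3OCc5ccccc5)c2O[C@H](c2ccc(OCc5ccccc5)c(OCc5ccccc5)c2)[C@H]1O | intermediate
20 | (−)-epicatechin-(4β→8)-(2R,3R)-taxifolin, CNP0210692.1 | O=C1c2c(O)cc(O)c([C@H]3c4c(O)cc(O)cc4O[C@H](c4ccc(O)c(O)c4)[C@@H]3O)c2O[C@H](c2ccc(O)c(O)c2)[C@H]1O | target

**Total step count:** 11. **Longest linear sequence:** 9 steps (1, 2, 3, 4, 7, 8, 9, 10, 11).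

**The three steps most likely to fail**

**Step 8.** The ynolate carries its negative charge on C3, next to the carbon that bears the ring D aryloxide. Expulsion of that aryloxide, or sluggish oxygen transfer to a hindered acetylide, may erode the step. The fallback sets out from 11 and avoids any anionic C3.
- Aerobic copper-catalysed oxidative amidation of the terminal alkyne with 2-oxazolidinone (CuCl2, pyridine, Na2CO3, O2, toluene, 70 °C) should give the N-alkynyl oxazolidinone (ynamide) F1.
- (CF3SO2)2NH-catalysed keteniminium–arene cyclisation of F1 should close the same bond and give the 4-(2-oxooxazolidin-3-yl)flav-3-ene F2.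
- Dihydroxylation of this enamide with OsO4 and N-methylmorpholine N-oxide, anti to the C2 aryl group, followed by collapse of the C4 hemiaminal, returns to the route at 19.

**Step 9.** Brønsted acid may ionise the benzylic and propargylic C2–O1 bond, with loss of configuration at C2. It may also desilylate the enol ether or cleave the interflavan bond. The fallback sets out from 11 and replaces the proton by a neutral π-acid acting on the plain alkyne.
- Ph3PAuNTf2 (monovalent gold, CH2Cl2, rt) should effect the 6-endo-dig hydroarylation to the 8-flavanyl flav-3-ene F3.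
- OsO4 with N-methylmorpholine N-oxide should dihydroxylate F3 anti to the C2 aryl group and give the 2,3-trans-3,4-cis flavan-3,4-diol F4.
- MnO2 in CH2Cl2 should oxidise only the activated benzylic C4 carbinol of F4, which returns to the route at 19.

**Step 7.** The phenol of 6 is flanked by the bulky flavanyl group and the carbinol is an electron-rich benzylic one. Slow displacement, and ionisation with erosion of configuration, may therefore compete. The fallback sets out from 6 and the racemic acetate 9 and uses a copper-catalysed enantioselective propargylic etherification (CuOSO2CF3·0.5C6H6, chiral 2,6-bis(4-phenyl-2-oxazolinyl)pyridine, i-Pr2NEt, 1,2-dichloroethane, −10 °C).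
- The phenoxide adds to the exposed γ carbon of a copper allenylidene, so the ligand rather than an SN2 event controls C2.
- The ligand antipode is chosen on the model phenol 5.
- The sequence skips step 6 and returns to the route at 11. This fallback makes no new compound, F0.

**Further compounds**
F1 | step 8 | N-alkynyl oxazolidinone (ynamide) derived from 11 | O=C1OCCN1C#C[C@@H](c4ccc(OCc5ccccc5)c(OCc5ccccc5)c4)Oc2cc(OCc5ccccc5)cc(OCc5ccccc5)c2[C@H]3c4c(OCc5ccccc5)cc(OCc5ccccc5)cc4O[C@H](c4ccc(OCc5ccccc5)c(OCc5ccccc5)c4)[C@@H]3OCc5ccccc5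
F2 | step 8 | 4-(2-oxooxazolidin-3-yl)flav-3-ene analogue of 16 | O=C1OCCN1C6=C[C@@H](c4ccc(OCc5ccccc5)c(OCc5ccccc5)c4)Oc2c6c(OCc5ccccc5)cc(OCc5ccccc5)c2[C@H]3c4c(OCc5ccccc5)cc(OCc5ccccc5)cc4O[C@H](c4ccc(OCc5ccccc5)c(OCc5ccccc5)c4)[C@@H]3OCc5ccccc5
F3 | step 9 | (2S)-5,7,3',4'-tetra-O-benzyl-8-[penta-O-benzyl-(−)-epicatechin-4β-yl]flav-3-ene | C1=C[C@@H](c4ccc(OCc5ccccc5)c(OCc5ccccc5)c4)Oc2c1c(OCc5ccccc5)cc(OCc5ccccc5)c2[C@H]3c4c(OCc5ccccc5)cc(OCc5ccccc5)cc4O[C@H](c4ccc(OCc5ccccc5)c(OCc5ccccc5)c4)[C@@H]3OCc5ccccc5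
F4 | step 9 | 2,3-trans-3,4-cis flavan-3,4-diol derived from F3 | O[C@H]1c2c(OCc5ccccc5)cc(OCc5ccccc5)c([C@H]3c4c(OCc5ccccc5)cc(OCc5ccccc5)cc4O[C@H](c4ccc(OCc5ccccc5)c(OCc5ccccc5)c4)[C@@H]3OCc5ccccc5)c2O[C@H](c2ccc(OCc5ccccc5)c(OCc5ccccc5)c2)[C@H]1O
F0 | step 7 | none | none
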